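## Analysis of the target

The target 9 is a flavonol. Benzene ring A is fused to the 4-pyranone ring C (O1, C2, C3, C4, C4a, C8a), and the 3,4,5-trimethoxyphenyl ring B sits on C2. It has no stereocenter and is planar. The only stereocenter on the way, C2 of flavanone 6, is formed racemic and returns to sp2 two steps later, so no stereochemical relationship has to be controlled. Seven oxygen substituents must be told apart: free hydroxyls at C3 and C5, and methyl ethers at C7, C8, C3', C4' and C5'. The 3-hydroxy-4-pyranone is an enolised 1,2-diketone that is oxidised by air in base. A free 5-hydroxyl next to a 7,8-dioxygenated ring A also lets ring C open and reclose onto the other ortho oxygen in hot mineral acid (Wessely–Moser rearrangement). The difficulties are therefore the C3 oxygen, the single free phenol among six aryl methyl ethers, and the very electron-rich ring A, which has to survive any oxidative step. The plan rests on C2, which is bonded to O1 and to C1' of ring B. At the CH2 oxidation level it is the methylene of a 3,4,5-trimethoxybenzyl ether of a ring A phenol, and a quinone oxidant can take hydride from it because the cation is stabilised by O1 and by ring B. C3 is the α-carbon of the ring A acetyl group, so as an enol derivative it is the matching nucleophile, and joining C3 to C2 closes ring C.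

## Retrosynthetic reasoning

**9 from 8 (C5 O–CH3 bond).** The 5-hydroxyl is traced back to a methyl ether, so that ring A stays a uniform tri-O-methyl system and acetophenone 1 can be used as bought. The methyl group also masks the phenol through the acidic steps, where a free 5-OH could trigger ring-opening isomerisation or ring nitrosation. The forward step has to cleave one aryl methyl ether out of six; the peri relationship of the 5-oxygen to C4=O is what singles it out.

**8 from 7 and 7 from 6 (C3–O bond and C2=C3 unsaturation).** Both the C3 oxygen and the ring C double bond are traced to the C3 methylene of flavanone 6. C3 is the only enolisable carbon of 6, so electrophilic nitrosation gives oxime 7, in which C3 already stands at the ketone oxidation level. Hydrolysis of 7 gives the 3,4-diketone, which is the keto tautomer of 8. This raises the oxidation level without an oxidant that could attack rings A and B. It also fixes a requirement on the key step: it must deliver the flavanone, not the flavone, because only the flavanone has an enolisable C3.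

**6 from 4 through 5 (C2–C3 bond, ring C).** The cut is made between C2 and C3 because the two ends carry complementary latent reactivity: C2 can become a cation by loss of hydride, and C3 is an enol carbon. The precursor 4 already holds the O1–C2 bond as a benzyl ether and C3 as the terminal carbon of an enol acetate. The forward reaction has to remove hydride from the OCH2 carbon to give oxocarbenium ion 5, let the enol acetate close the six-membered ring, and lose the acetyl group, all without water and without dehydrogenating 6.

**4 from 3 (enol O–acyl bond).** The enol acetate is taken back to methyl ketone 3. Only the acetyl methyl can enolise, so the regiochemistry is not in question. The forward step is done under basic, cold conditions, since the electron-rich benzyl aryl ether in 3 would be at risk in a hot acid-catalysed enol ester exchange.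

**3 from 1 and 2 (O1–C2 ether bond).** Cutting the aryl O–CH2 bond gives the phenolic acetophenone 1 and benzyl chloride 2. One alkylation brings in ring B together with C2, and 1 and 2 between them hold every carbon of 9.

## Alternatives that were turned down

**Alternative 1:** Ring A is built last, by cutting C4a–C5 and C8–C8a. The precursor A2 is a 3-benzyloxy-2-aryl-4-pyranone carrying a 3,4-dimethoxycyclobutenone on the carbon that becomes C8a. On heating, A2 should open to a dienylketene, which closes by six-electron electrocyclisation onto the neighbouring pyranone C=C bond and enolises to the 3-O-benzyl flavonol A1; hydrogenolysis would finish.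
- For: every ring A oxygen is placed by construction. The 5-OH arrives free from the ketene carbon, so no selective demethylation is needed, and the C3 oxygen is present from the start. On oxygen differentiation this plan is stronger than the chosen one.
- Against: A2 needs a pyranone metallated next to the ring oxygen, which is prone to attack its own carbonyl. It also needs regioselective addition to a cyclobutenedione, methylation of a tertiary alkoxide, and a separate multi-step build of the pyranone bearing ring B. The electrocyclisation must engage a vinylogous ester double bond rather than a simple arene or alkene. The count would be near ten steps.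
- Comparison: the chosen route reaches its key-step precursor in two steps from catalogue compounds and confines the uncertainty to one reaction.

**Alternative 2:** Ring C is closed at O1–C8a. The precursor A4 is a 2-acyl-5-methoxy-1,4-benzoquinone whose acyl group is the ring B β-diketone chain. Its enol oxygen adds to the free quinone carbon next to the acyl group, and tautomerisation gives the 5,8-dihydroxy-7-methoxyflavone A3, the quinone having served as internal oxidant.
- For: the conjugate addition is polarity-matched and better grounded than the new oxidative closure. No external oxidant is needed. The two phenols of A3 differ by chelation, so 8-O-methylation should be selective and the 5-OH needs no demethylation. On both points it is stronger than the chosen route.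
- Against: A3 has no C3 oxygen, and a flavone C3 is not enolisable. Late hydroxylation (epoxidation or metalation, boration, oxidation) with 5-OH protection would add three or four steps. A4 is a strong electrophile that must be generated by oxidation in the presence of an oxidation-prone β-diketone, whose central carbon can also add to the quinone.
- Comparison: the chosen route delivers a flavanone whose C3 methylene is functionalised directly, and it is shorter overall.

**Alternative 3:** Ring C is closed at C3–C4 from dialdehyde A6, in which the ring A aldehyde sits ortho to an O–CH(aryl)–CHO chain. A triazolium-derived carbene converts the ring A aldehyde into an acyl anion equivalent that adds to the aliphatic aldehyde, giving the trans dihydroflavonol A5.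
- For: intramolecular benzoin closure to chromanones is known chemistry, and A5 already carries the C3 oxygen, so one dehydrogenation replaces the nitrosation and hydrolysis pair. On these two points it is stronger than the chosen route.
- Against: the α-aryl-α-aryloxy aldehyde in A6 enolises very easily, and under the basic conditions its α-carbon can add to the ring A aldehyde to give a five-membered ring. The hindered, electron-rich ring A aldehyde is the poorer acyl donor, so the isomeric 4-hydroxy-3-ketone is a likely competitor. Making A6 needs protection and redox adjustment of two different aldehydes, roughly five steps before the key step. Both stereocenters of A5 are erased afterwards.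
- Comparison: the chosen route offers a stable precursor in two steps and also makes and erases one stereocenter, but without any selectivity demand on it.

Key step: step 3

Assumption: acetophenone 1 is taken as a catalogue compound and used as bought.

Remark: flavanone 6 and oxime 7 are racemic at C2; one enantiomer is drawn, and the centre disappears in step 5.

## Route

Step 1
Reactants: 1 2'-hydroxy-3',4',6'-trimethoxyacetophenone; 2 3,4,5-trimethoxybenzyl chloride
Product: 3 1-{3,4,6-trimethoxy-2-[(3,4,5-trimethoxybenzyl)oxy]phenyl}ethanone
Conditions: K2CO3, KI (cat.), DMF, 60 °C
Reagents that add atoms: none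
Why: Williamson ether synthesis: carbonate in DMF deprotonates the hydrogen-bonded 2'-hydroxyl and the phenoxide displaces halide from the activated benzylic carbon (iodide formed in situ by halide exchange speeds this up); the acetyl methyl is far less acidic and is not alkylated.

Step 2
Reactants: 3 1-{3,4,6-trimethoxy-2-[(3,4,5-trimethoxybenzyl)oxy]phenyl}ethanone
Product: 4 1-{3,4,6-trimethoxy-2-[(3,4,5-trimethoxybenzyl)oxy]phenyl}vinyl acetate
Conditions: KN(SiMe3)2, THF, −78 °C; then Ac2O, −78 → 0 °C; pH 7 work-up
Reagents that add atoms: acetic anhydride CC(=O)OC(C)=O
Why: Kinetic enolate formation and O-acylation: the acetyl methyl is the only enolisable position and the dissociated potassium enolate should react with the hard anhydride at oxygen to give the enol acetate; the cold basic conditions leave the acid-sensitive trimethoxybenzyl aryl ether untouched.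

Step 3
Reactants: 4 1-{3,4,6-trimethoxy-2-[(3,4,5-trimethoxybenzyl)oxy]phenyl}vinyl acetate
Product: 6 (±)-5,7,8-trimethoxy-2-(3,4,5-trimethoxyphenyl)chroman-4-one, via benzylic oxocarbenium ion 5 (not isolated)
Conditions: DDQ (1.2 equiv), 2,6-dichloropyridine, LiClO4, 4 Å MS, ClCH2CH2Cl, 0 °C → rt
Reagents that add atoms: none
Why: Proposed new method: DDQ should form a charge-transfer complex with the electron-rich arenes of 4, and electron transfer followed by loss of a hydrogen atom (net hydride transfer) from the O–CH2–aryl carbon gives oxocarbenium ion 5, the same event that starts the known oxidative removal of alkoxybenzyl groups from phenols, here run without water so that the ion survives. The tethered enol acetate then adds through its terminal CH2 carbon to C2, and the acetoxycarbenium ion so formed gives up its acetyl group (to the hydroquinone anion or to water on work-up) to reveal the C4 ketone of 6. The closest known reaction type is DDQ-mediated oxidative C–H cleavage of benzylic alkyl ethers with capture of the oxocarbenium ion by a tethered enol acetate to give tetrahydropyran-4-ones; new here is that the ether oxygen is a phenol oxygen, a weaker donor. Ring C closes in a 6-endo-trig mode with respect to the C2=O1 oxocarbenium bond, and the enol C=C bond also lies inside the new ring. The new stereocenter C2 is formed without any controlling element, so 6 is expected as a racemate, which is acceptable because C2 becomes sp2 again in step 5. The step needs site selectivity for the OCH2 hydrogens over the methoxy hydrogens, which is secured because only this carbon is both benzylic and oxygen-bearing. It also needs the oxidation to stop at the flavanone, secured by near-stoichiometric DDQ at or below room temperature, where dehydrogenation of a flavanone (which needs enolisation and heat) should not compete. 2,6-Dichloropyridine buffers the acidic hydroquinone without adding to the cation, LiClO4 loosens the ion pair, and the sieves keep out water that would turn the closure into plain debenzylation.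

Step 4
Reactants: 6 (±)-5,7,8-trimethoxy-2-(3,4,5-trimethoxyphenyl)chroman-4-one
Product: 7 (±)-3-(hydroxyimino)-5,7,8-trimethoxy-2-(3,4,5-trimethoxyphenyl)chroman-4-one
Conditions: isoamyl nitrite, conc. HCl, EtOH, 40 °C
Reagents that add atoms: isoamyl nitrite CC(C)CCON=O
Why: Acid-catalysed α-nitrosation of a ketone: the enol of 6 attacks the nitrosonium equivalent from the nitrite ester at C3, the only enolisable carbon, and the C-nitroso compound tautomerises to the oxime (first half of the classical isonitroso route from flavanones to flavonols); the methyl-capped, carbonyl-deactivated ring A should not be nitrosated, C2 is untouched and the oxime geometry is of no consequence.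

Step 5
Reactants: 7 (±)-3-(hydroxyimino)-5,7,8-trimethoxy-2-(3,4,5-trimethoxyphenyl)chroman-4-one
Product: 8 3-hydroxy-5,7,8-trimethoxy-2-(3,4,5-trimethoxyphenyl)-4H-chromen-4-one
Conditions: 10% aq. H2SO4, AcOH, 100 °C
Reagents that add atoms: water O
Why: Hydrolysis of an α-oximino ketone: water replaces hydroxylamine at C3 to give the 3,4-diketone, which enolises toward C2 into the conjugated 3-hydroxy-4-pyranone, so the C2 stereocenter disappears; the 5-O-methyl group blocks acid-induced ring-opening isomerisation of ring A.

Step 6
Reactants: 8 3-hydroxy-5,7,8-trimethoxy-2-(3,4,5-trimethoxyphenyl)-4H-chromen-4-one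
Product: 9 3,5-dihydroxy-7,8-dimethoxy-2-(3,4,5-trimethoxyphenyl)-4H-chromen-4-one (3,5-dihydroxy-7,8,3',4',5'-pentamethoxyflavone)
Conditions: BCl3 (3 equiv), CH2Cl2, −78 → 0 °C; then aq. HCl
Reagents that add atoms: none
Why: Chelation-directed ether cleavage, the standard selective 5-O-demethylation of 5-methoxyflavones: once the 3-hydroxyl is a borate, a further BCl3 binds between C4=O and the peri 5-methoxy oxygen and chloride removes that methyl group, while the 7-, 8- and ring B methoxy groups have no carbonyl to assist; aqueous acid frees both hydroxyls.

## Compound list

1 | 2'-hydroxy-3',4',6'-trimethoxyacetophenone | CC(=O)c1c(O)c(OC)c(OC)cc1OC | starting material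
2 | 3,4,5-trimethoxybenzyl chloride | COc1cc(CCl)cc(OC)c1OC | starting material
3 | 1-{3,4,6-trimethoxy-2-[(3,4,5-trimethoxybenzyl)oxy]phenyl}ethanone | CC(=O)c1c(OC)cc(OC)c(OC)c1OCc1cc(OC)c(OC)c(OC)c1 | intermediate
4 | 1-{3,4,6-trimethoxy-2-[(3,4,5-trimethoxybenzyl)oxy]phenyl}vinyl acetate | CC(=O)OC(=C)c1c(OC)cc(OC)c(OC)c1OCc1cc(OC)c(OC)c(OC)c1 | intermediate
5 | benzylic oxocarbenium ion from 4 by loss of hydride at the OCH2 carbon (cation, not isolated; geometry about O=C not defined) | CC(=O)OC(=C)c1c(OC)cc(OC)c(OC)c1[O+]=Cc1cc(OC)c(OC)c(OC)c1 | intermediate
6 | (±)-5,7,8-trimethoxy-2-(3,4,5-trimethoxyphenyl)chroman-4-one (racemic; 2S enantiomer drawn) | COc1cc(cc(OC)c1OC)[C@@H]1CC(=O)c2c(OC)cc(OC)c(OC)c2O1 | intermediate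
7 | (±)-3-(hydroxyimino)-5,7,8-trimethoxy-2-(3,4,5-trimethoxyphenyl)chroman-4-one (racemic; one enantiomer drawn; oxime geometry not defined) | COc1cc(cc(OC)c1OC)[C@@H]1C(=NO)C(=O)c2c(OC)cc(OC)c(OC)c2O1 | intermediate
8 | 3-hydroxy-5,7,8-trimethoxy-2-(3,4,5-trimethoxyphenyl)-4H-chromen-4-one | COc1cc(-c2oc3c(OC)c(OC)cc(OC)c3c(=O)c2O)cc(OC)c1OC | intermediate
9 | 3,5-dihydroxy-7,8-dimethoxy-2-(3,4,5-trimethoxyphenyl)-4H-chromen-4-one | COc1cc(-c2oc3c(OC)c(OC)cc(O)c3c(=O)c2O)cc(OC)c1OC | target

## Step count and risks

Total step count: 6. Longest linear sequence: 6 steps (1 to 9); compound 2 is used as bought.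

**Step 3 (key step, proposed new method).**
- Risk: hydride abstraction that is too slow or misdirected. The aryloxy oxygen shares its lone pair with ring A, and the 4'-methoxy group is twisted by its two neighbours, so ion 5 is less stabilised than in the alkyl ether cases.
- If electron transfer comes mainly from ring A, mesolytic cleavage of the O–CH2 bond or oxidative coupling through the free ring A position can take over. Traces of water turn the closure into debenzylation.
- Forcing the reaction with heat or excess oxidant risks dehydrogenation beyond the flavanone level, which would block the nitrosation at C3. Over-oxidised material could still be brought to 8 by the detour given under step 4.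
- Fallback (known chemistry): set out from 1 and condense it with 3,4,5-trimethoxybenzaldehyde F1 (KOH, EtOH, rt; Claisen–Schmidt condensation) to give (E)-1-(2-hydroxy-3,4,6-trimethoxyphenyl)-3-(3,4,5-trimethoxyphenyl)prop-2-en-1-one F2. Close ring C by oxa-Michael addition of the 2'-hydroxyl (NaOAc, EtOH, reflux). This comes back to the route at 6. It gives up the C2–C3 closure for an O1–C2 closure but keeps the end-game unchanged.

**Step 4 (together with step 5).**
- Risk: nitrosation on the electron-rich ring A instead of C3, or acid-induced opening of ring C to the chalcone under the HCl conditions. In the following hydrolysis the α-oximino ketone may fragment (Beckmann-type cleavage of the C3–C4 bond) instead of exchanging with water.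
- Fallback: set out from 6 and dehydrogenate it (I2, DMSO, 110 °C) to 5,7,8-trimethoxy-2-(3,4,5-trimethoxyphenyl)-4H-chromen-4-one F3. Epoxidise the C2=C3 bond with dimethyldioxirane (acetone/CH2Cl2, 0 °C) to (±)-2,3-epoxy-5,7,8-trimethoxy-2-(3,4,5-trimethoxyphenyl)chroman-4-one F4. Open the epoxide with catalytic TsOH in CH2Cl2, which gives the flavonol by loss of the C3 proton. This comes back to the route at 8 and bypasses both the nitrosation and the hydrolysis.

**Step 6.**
- Risk: incomplete cleavage because the 3-O-borate already occupies the C4 carbonyl, or loss of a crowded methyl ether (8-OMe or 4'-OMe) if the mixture is warmed to force conversion.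
- Fallback: set out from 8 and acetylate the 3-hydroxyl (Ac2O, pyridine) to 5,7,8-trimethoxy-4-oxo-2-(3,4,5-trimethoxyphenyl)-4H-chromen-3-yl acetate F5, so that the only chelation site is C4=O with 5-OMe. Demethylate with BCl3 (CH2Cl2, −78 → 0 °C) to 5-hydroxy-7,8-dimethoxy-4-oxo-2-(3,4,5-trimethoxyphenyl)-4H-chromen-3-yl acetate F6. Remove the acetate by methanolysis (K2CO3, MeOH, 0 °C, under argon). This comes back to the route at 9.

**Step 2.**
- Risk: C-acylation of the enolate to a 1,3-diketone in competition with O-acylation, or hydrolysis of the enol acetate back to 3 during isolation.
- Fallback: set out from 3 and use acid-catalysed enol ester exchange with isopropenyl acetate (cat. TsOH, reflux, acetone distilled off), a thermodynamic method that involves no enolate. It comes back to the route at 4 and makes no new compound (F0). Its own risk is ionisation of the benzyl ether, so it is held in reserve.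

## Further compounds

F1 | step 3 | 3,4,5-trimethoxybenzaldehyde (bought reagent of the fallback) | COc1cc(C=O)cc(OC)c1OC
F2 | step 3 | (E)-1-(2-hydroxy-3,4,6-trimethoxyphenyl)-3-(3,4,5-trimethoxyphenyl)prop-2-en-1-one | COc1cc(/C=C/C(=O)c2c(O)c(OC)c(OC)cc2OC)cc(OC)c1OC
F3 | step 4 | 5,7,8-trimethoxy-2-(3,4,5-trimethoxyphenyl)-4H-chromen-4-one | COc1cc(-c2cc(=O)c3c(OC)cc(OC)c(OC)c3o2)cc(OC)c1OC
F4 | step 4 | (±)-2,3-epoxy-5,7,8-trimethoxy-2-(3,4,5-trimethoxyphenyl)chroman-4-one (racemic; cis-fused; one enantiomer drawn) | COc1cc(cc(OC)c1OC)[C@]12O[C@H]1C(=O)c1c(OC)cc(OC)c(OC)c1O2
F5 | step 6 | 5,7,8-trimethoxy-4-oxo-2-(3,4,5-trimethoxyphenyl)-4H-chromen-3-yl acetate | COc1cc(-c2oc3c(OC)c(OC)cc(OC)c3c(=O)c2OC(C)=O)cc(OC)c1OC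
F6 | step 6 | 5-hydroxy-7,8-dimethoxy-4-oxo-2-(3,4,5-trimethoxyphenyl)-4H-chromen-3-yl acetate | COc1cc(-c2oc3c(OC)c(OC)cc(O)c3c(=O)c2OC(C)=O)cc(OC)c1OC
F0 | step 2 | none | none
A1 | alternative 1 | 3-(benzyloxy)-5-hydroxy-7,8-dimethoxy-2-(3,4,5-trimethoxyphenyl)-4H-chromen-4-one | COc1cc(-c2oc3c(OC)c(OC)cc(O)c3c(=O)c2OCc2ccccc2)cc(OC)c1OC
A2 | alternative 1 | 4-[5-(benzyloxy)-4-oxo-6-(3,4,5-trimethoxyphenyl)-4H-pyran-2-yl]-3,4-dimethoxycyclobut-2-en-1-one (racemic; drawn without descriptor) | COC1=CC(=O)C1(OC)c1cc(=O)c(OCc2ccccc2)c(-c2cc(OC)c(OC)c(OC)c2)o1
A3 | alternative 2 | 5,8-dihydroxy-7-methoxy-2-(3,4,5-trimethoxyphenyl)-4H-chromen-4-one | COc1cc(-c2cc(=O)c3c(O)cc(OC)c(O)c3o2)cc(OC)c1OC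
A4 | alternative 2 | 1-(4-methoxy-3,6-dioxocyclohexa-1,4-dien-1-yl)-3-(3,4,5-trimethoxyphenyl)propane-1,3-dione | COC1=CC(=O)C(=CC1=O)C(=O)CC(=O)c1cc(OC)c(OC)c(OC)c1
A5 | alternative 3 | trans-3-hydroxy-5,7,8-trimethoxy-2-(3,4,5-trimethoxyphenyl)chroman-4-one (racemic; one enantiomer drawn) | COc1cc(cc(OC)c1OC)[C@@H]1[C@@H](O)C(=O)c2c(OC)cc(OC)c(OC)c2O1
A6 | alternative 3 | 2-(2-formyl-3,5,6-trimethoxyphenoxy)-2-(3,4,5-trimethoxyphenyl)acetaldehyde (racemic; one enantiomer drawn) | O=C[C@@H](Oc1c(C=O)c(OC)cc(OC)c1OC)c1cc(OC)c(OC)c(OC)c1
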